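## The problem

The target is a [3.3]metacyclophane. Its 12-membered ring is built from two 4,6-dihydroxy-1,3-phenylene linkers (ArA, ArB), two ketone carbonyls and the C3–C4 bonds of two 1-methylcyclohexenes (rings A and B). In each ring C1 bears the methyl group, C1=C2 is the alkene, C3 carries the linker aryl, C4 the ketone and C5 a 2,4-dihydroxyphenyl group. ArA sits on ring A C3 and is acylated by the ring B C4 carbonyl; ArB sits on ring B C3 and is acylated by the ring A C4 carbonyl.

Each ring has three contiguous stereocentres, ring A (3R,4S,5R) and ring B (3R,4R,5R). In both rings the C3 and C5 aryl groups are trans, but the acyl group is cis to the C3 aryl in ring A and cis to the C5 aryl in ring B. Ring A therefore has the pattern of an endo Diels–Alder adduct of an E enone with an E 1-aryl diene, whereas ring B cannot arise from an E enone at all.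

C4 of each ring is α to a ketone and can epimerise, while C3 and C5 cannot. C3 and C5 must therefore be fixed early, and C4 must be created stereospecifically and then kept away from strong base. Eight phenols and two trisubstituted alkenes that cyclise onto neighbouring phenols under strong acid call for acetal protection and a mild last step.

The feature that opens ring B is the exocyclic aryl ketone on C4 next to the aryl-bearing C5. Placing the carbonyl carbon between C4 and C5 gives a cycloheptene with a tertiary benzylic carbinol beside a bromine-bearing carbon. Contraction of that halohydrin inverts C4 and retains C5, which delivers the awkward cis C4/C5 pair.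

## Retrosynthesis

**41 from 40.** The last operation is removal of seven methoxymethyl groups from 40. These acetals tolerate organometallic, basic and palladium steps and leave under mild acid.

**40 from 39.** Ring A is cut at C3–C4 and C5–C6, an intramolecular Diels–Alder reaction of the ArB enone with the ArA diene in 39. Against an aryl–acyl macrocyclisation this cut forms two C–C bonds, three stereocentres and the 12-membered ring at once. The forward reaction must be endo and face-selective, so the phenol ortho to the enone carbonyl is left free in 39 for a chiral boron template.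

**39 from 34, 5 and 10.** The enone is attached at the ArB–C(=O) bond by Stille acylation of stannane 35 with acid 5, giving 37. The diene is attached at ArA by Suzuki coupling with boronate 10. This needs two halides of different reactivity in 34, bromine on ArB and chlorine on ArA. Both couplings run without strong base, which protects C4.

**34 from 32 (key step).** The C4–C5 bond of ring B is cut and C5 is rejoined to the carbonyl carbon, leading to cis-bromohydrin 32. Epimerisation cannot replace this cut because the two C4 epimers are of similar energy, and a cycloaddition would need a Z enone. The precursor has four contiguous centres on a seven-membered ring, where cyclic control is available. The forward step asks only for antiperiplanar migration of the ring bond.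

**32 from 29 and 8.** The ArA–carbinol bond is cut. The arylcerium reagent from 8 adds to α-bromoketone 29 on the face away from bromine and the C7 aryl.

**29 from 27 and 26.** Bromine is placed by SN2 inversion of the α-hydroxyl of 27, which comes from silyl ether 26. Direct bromination of the ketone would go to the more acidic benzylic C7, so the oxygen serves as the regiochemical marker and its configuration fixes that of bromine.

**26 from 24, 22 and 23.** The ring is cut at C4=C5 by ring-closing metathesis of 24 and at C6–C7 by alkylation of benzyl ketone 22 with 23. C7 is set by equilibration to the isomer with the C3 and C7 aryl groups equatorial.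

**22 from 20 and 4, back to 13.** The C1–C7 bond comes from benzyl chloride 4 and N-methoxy-N-methylamide 20. The C2 oxygen of 18 and the C3 centre of 17 come from auxiliary-controlled hydroxylation and conjugate addition on imide 16, made from acid 14 and aldehyde 13.

**Building blocks.** 13 comes from 11; 4 and 5 come from 1 through 2; 8 comes from 6; 10 comes from 9.

## Roads not taken

**Alternative 1:** The cut is the ArA–C(=O) bond, with ring B held as a cis-fused lactone between its C4 carboxyl and the ortho oxygen of its C5 aryl. Zerovalent palladium with an N-heterocyclic carbene would insert into the acyl–oxygen bond and the acylpalladium would be arylated by an ArA boronate in the same molecule, giving A1. Its merit is real: the cis C4/C5 relation is locked in a lactone and does not depend on a migration, and ketone and macrocycle form together. Its weak points are the acyl C–O activation of a hindered secondary-alkyl aryl ester in a 12-membered closure (decarbonylation, protodeboronation of an electron-rich boronate) and the need for a separate stereocontrolled route to the ring B lactone. On security of the ring B stereochemistry this road is at least as good. The chosen plan sets against it a stereospecific rearrangement of a classical type and an intermolecular carbonyl addition for the ArA–carbonyl bond.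

**Alternative 2:** The cut is the ring A C3–ArA bond. An allylic alcohol would be ionised and the allyl cation captured by the ortho carbon of the aryl ester of the C4 carboxyl, giving the cis-fused lactone A2. The tether fixes the cis C3/C4 junction from an enantiopure ring A acid, which is more secure than the face selectivity of the cycloaddition chosen here, and this is conceded. Against it stand acid ionisation next to acetal-protected phenols, two possible sites on the arene and on the allyl cation, and the two aryl–acyl bonds, one of them a macrocyclisation, that still remain. The chosen plan sets against it the closure of ring A and the macrocycle in one ligand-controlled step and fewer steps after ring B.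

**Alternative 3:** The cut is the ArB–C(=O) bond, traced back to a 14-membered aryl macrolactone. Irradiation would cleave the acyl–oxygen bond and recombine the pair at the ortho carbon, contracting the ring to the diketone A3. Macrolactonisation is reliable and no metal is needed, which is in its favour. The weak points are two free ortho positions on ArB, decarbonylation of the secondary acyl radical, and competing photochemistry of the other ortho-hydroxyaryl ketone and the alkenes. The chosen plan avoids light-driven steps and fixes the site of acylation by the position of a halogen.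

Key step: step 22

Abbreviations in names: ArB = 5-bromo-2-(methoxymethoxy)-4-(triisopropylsilyloxy)phenyl; ArM = 2,4-bis(methoxymethoxy)phenyl; ArA = 5-chloro-2,4-bis(methoxymethoxy)phenyl; Xc = (4R)-4-benzyl-2-oxo-1,3-oxazolidin-3-yl. Cycloheptene intermediates are numbered C1 (carbonyl or carbinol), C2 (O or Br), C3 (ArB), C4=C5(Me), C6, C7 (ArM); C2, C7 and C1 become C4, C5 and the ketone carbon of ring B.

The enantiomer of VANOL in step 26 is chosen so that its boron complex exposes the enone face that leads to (3R,4S,5R) in ring A.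

## Route

Step 1
Reactants: 1 2,4-dihydroxybenzaldehyde
Product: 2 2,4-bis(methoxymethoxy)benzaldehyde
Conditions: MeOCH2Cl, iPr2NEt, CH2Cl2, 0 → 40 °C
Reagents that add atoms: chloromethyl methyl ether, COCCl
Why: O-alkylation of both phenols; the hydrogen-bonded ortho phenol needs excess reagent and warming.

Step 2
Reactants: 2 2,4-bis(methoxymethoxy)benzaldehyde
Product: 3 [2,4-bis(methoxymethoxy)phenyl]methanol
Conditions: NaBH4, MeOH, 0 °C
Reagents that add atoms: none
Why: Borohydride reduction of the aldehyde.

Step 3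
Reactants: 3 [2,4-bis(methoxymethoxy)phenyl]methanol
Product: 4 1-(chloromethyl)-2,4-bis(methoxymethoxy)benzene
Conditions: PPh3, N-chlorosuccinimide, THF, 0 °C
Reagents that add atoms: N-chlorosuccinimide, O=C1CCC(=O)N1Cl
Why: Appel-type chlorination under neutral conditions that spare the acetals; the reactive benzylic chloride is used at once.

Step 4
Reactants: 2 2,4-bis(methoxymethoxy)benzaldehyde
Product: 5 (2E)-3-ArM-prop-2-enoic acid
Conditions: malonic acid, pyridine, piperidine (cat.), 80 °C
Reagents that add atoms: malonic acid, OC(=O)CC(=O)O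
Why: Knoevenagel–Doebner condensation with decarboxylation gives the E acid.

Step 5
Reactants: 6 4-chlorobenzene-1,3-diol
Product: 7 4-bromo-6-chlorobenzene-1,3-diol
Conditions: N-bromosuccinimide, MeCN, 0 °C
Reagents that add atoms: N-bromosuccinimide, O=C1CCC(=O)N1Br
Why: Electrophilic bromination at C6, ortho to one hydroxyl and para to the other and less hindered than C2.

Step 6
Reactants: 7 4-bromo-6-chlorobenzene-1,3-diol
Product: 8 1-bromo-5-chloro-2,4-bis(methoxymethoxy)benzene
Conditions: MeOCH2Cl, iPr2NEt, CH2Cl2, 25 °C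
Reagents that add atoms: chloromethyl methyl ether, COCCl
Why: O-alkylation of both phenols.

Step 7
Reactants: 9 2-methylbut-1-en-3-yne
Product: 10 4,4,5,5-tetramethyl-2-[(1E)-3-methylbuta-1,3-dien-1-yl]-1,3,2-dioxaborolane
Conditions: pinacolborane, Cp2Zr(H)Cl (5 mol%), Et3N (10 mol%), 60 °C
Reagents that add atoms: pinacolborane, CC1(C)OBOC1(C)C
Why: Zirconium-catalysed syn hydroboration of the terminal alkyne puts boron at the terminus and gives the E dienyl boronate; the 1,1-disubstituted alkene is untouched.

Step 8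
Reactants: 11 5-bromo-2,4-dihydroxybenzaldehyde
Product: 12 5-bromo-2-hydroxy-4-(triisopropylsilyloxy)benzaldehyde
Conditions: iPr3SiCl, imidazole, DMF, 0 °C
Reagents that add atoms: chlorotriisopropylsilane, CC(C)[Si](Cl)(C(C)C)C(C)C
Why: Selective silylation of the more acidic 4-OH; the 2-OH is hydrogen-bonded to the aldehyde.

Step 9
Reactants: 12 5-bromo-2-hydroxy-4-(triisopropylsilyloxy)benzaldehyde
Product: 13 5-bromo-2-(methoxymethoxy)-4-(triisopropylsilyloxy)benzaldehyde
Conditions: MeOCH2Cl, iPr2NEt, CH2Cl2, 0 → 40 °C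
Reagents that add atoms: chloromethyl methyl ether, COCCl
Why: O-alkylation of the remaining phenol.

Step 10
Reactants: 13 5-bromo-2-(methoxymethoxy)-4-(triisopropylsilyloxy)benzaldehyde
Product: 14 (2E)-3-ArB-prop-2-enoic acid
Conditions: malonic acid, pyridine, piperidine (cat.), 70 °C
Reagents that add atoms: malonic acid, OC(=O)CC(=O)O
Why: Knoevenagel–Doebner condensation gives the E acid; the bulky aryl silyl ether should survive the amine medium.

Step 11
Reactants: 14 (2E)-3-ArB-prop-2-enoic acid
Product: 16 (2E)-3-ArB-prop-2-enoyl-Xc imide, via mixed pivalic anhydride 15 (not isolated)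
Conditions: t-BuCOCl, Et3N, THF, −20 °C; then (R)-4-benzyl-1,3-oxazolidin-2-one, LiCl, 25 °C
Reagents that add atoms: (R)-4-benzyl-1,3-oxazolidin-2-one, O=C1N[C@H](Cc2ccccc2)CO1
Why: N-acylation of the oxazolidinone auxiliary through the mixed anhydride with LiCl/Et3N activation.

Step 12
Reactants: 16 (2E)-3-ArB-prop-2-enoyl-Xc imide
Product: 17 (3S)-3-ArB-pent-4-enoyl-Xc imide
Conditions: CH2=CHMgBr, CuBr·SMe2 (0.2 equiv), THF/Me2S, −78 → −20 °C
Reagents that add atoms: vinylmagnesium bromide, C=C[Mg]Br
Why: Copper-mediated conjugate addition to the magnesium-chelated s-cis enoyl imide from the face opposite the benzyl group sets C3 as S.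

Step 13
Reactants: 17 (3S)-3-ArB-pent-4-enoyl-Xc imide
Product: 18 (2R,3S)-2-hydroxy-3-ArB-pent-4-enoyl-Xc imide
Conditions: NaN(SiMe3)2, THF, −78 °C; 2-(phenylsulfonyl)-3-phenyloxaziridine; AcOH
Reagents that add atoms: 2-(phenylsulfonyl)-3-phenyloxaziridine, O=S(=O)(N1OC1c1ccccc1)c1ccccc1
Why: Auxiliary-controlled hydroxylation of the chelated Z sodium enolate on the face away from the benzyl group sets C2 as R, the configuration that places oxygen cis to ArB in the later ring.

Step 14
Reactants: 18 (2R,3S)-2-hydroxy-3-ArB-pent-4-enoyl-Xc imide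
Product: 19 (2R,3S)-2-hydroxy-N-methoxy-N-methyl-3-ArB-pent-4-enamide
Conditions: MeNH(OMe)·HCl, AlMe3, CH2Cl2, 0 → 25 °C
Reagents that add atoms: N,O-dimethylhydroxylamine hydrochloride, CNOC.Cl
Why: Aluminium amide transamination, helped by the aluminium alkoxide of the free hydroxyl, releases the auxiliary without touching C2.

Step 15
Reactants: 19 (2R,3S)-2-hydroxy-N-methoxy-N-methyl-3-ArB-pent-4-enamide
Product: 20 (2R,3S)-N-methoxy-N-methyl-3-ArB-2-(triethylsilyloxy)pent-4-enamide
Conditions: Et3SiCl, imidazole, DMF, 25 °C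
Reagents that add atoms: chlorotriethylsilane, CC[Si](Cl)(CC)CC
Why: Silylation masks the secondary alcohol for the base-mediated steps that follow.

Step 16
Reactants: 20 (2R,3S)-N-methoxy-N-methyl-3-ArB-2-(triethylsilyloxy)pent-4-enamide, 4 1-(chloromethyl)-2,4-bis(methoxymethoxy)benzene
Product: 22 (3R,4S)-1-ArM-4-ArB-3-(triethylsilyloxy)hex-5-en-2-one, via benzylmagnesium chloride 21 (not isolated)
Conditions: 4, Mg, THF, 0 °C; then 20, 0 °C
Reagents that add atoms: none
Why: Grignard addition to the N-methoxy-N-methylamide stops at the ketone through the chelated tetrahedral intermediate; the aryl bromide is inert to a benzylic Grignard reagent.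

Step 17
Reactants: 22 (3R,4S)-1-ArM-4-ArB-3-(triethylsilyloxy)hex-5-en-2-one, 23 3-chloro-2-methylprop-1-ene
Product: 24 (6R,7S)-4-ArM-7-ArB-2-methyl-6-(triethylsilyloxy)nona-1,8-dien-5-one (both C4 epimers)
Conditions: KN(SiMe3)2, THF, −78 °C; 23, NaI (cat.), −78 → 0 °C
Reagents that add atoms: none
Why: The benzylic α-proton is far more acidic than the α-silyloxy one, so the enolate forms on the benzylic side only and is C-alkylated; the new centre forms as a mixture and is corrected in step 18.

Step 18
Reactants: 24 (6R,7S)-4-ArM-7-ArB-2-methyl-6-(triethylsilyloxy)nona-1,8-dien-5-one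
Product: 26 (2R,3S,7S)-7-ArM-3-ArB-5-methyl-2-(triethylsilyloxy)cyclohept-4-en-1-one, via C7-epimer mixture 25 (not isolated)
Conditions: second-generation Grubbs catalyst RuCl2(=CHPh)(PCy3)(H2IMes) (5 mol%), CH2Cl2 (2 mM), 40 °C; then DBU (0.2 equiv), 25 °C
Reagents that add atoms: none
Why: Ring-closing metathesis of the vinyl and isopropenyl groups gives the trisubstituted cycloheptene; DBU then equilibrates the benzylic C7 to the isomer with the C3 and C7 aryl groups both equatorial (trans), while the less acidic α-silyloxy centre is not touched.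

Step 19
Reactants: 26 (2R,3S,7S)-7-ArM-3-ArB-5-methyl-2-(triethylsilyloxy)cyclohept-4-en-1-one
Product: 27 (2R,3S,7S)-2-hydroxy-7-ArM-3-ArB-5-methylcyclohept-4-en-1-one
Conditions: HF·pyridine, pyridine, THF, 0 °C
Reagents that add atoms: none
Why: Buffered fluoride cleaves the alkyl triethylsilyl ether much faster than the hindered aryl triisopropylsilyl ether.

Step 20
Reactants: 27 (2R,3S,7S)-2-hydroxy-7-ArM-3-ArB-5-methylcyclohept-4-en-1-one
Product: 29 (2S,3S,7S)-2-bromo-7-ArM-3-ArB-5-methylcyclohept-4-en-1-one, via triflate 28 (not isolated)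
Conditions: Tf2O, 2,6-lutidine, CH2Cl2, −78 °C; then Bu4NBr (1.05 equiv), −78 → −20 °C
Reagents that add atoms: tetrabutylammonium bromide, CCCC[N+](CCCC)(CCCC)CCCC.[Br-]
Why: The axial α-hydroxyl is triflated and displaced by bromide in a carbonyl-accelerated SN2 reaction; inversion puts bromine equatorial, trans to ArB and cis to the C7 aryl.

Step 21
Reactants: 29 (2S,3S,7S)-2-bromo-7-ArM-3-ArB-5-methylcyclohept-4-en-1-one, 8 1-bromo-5-chloro-2,4-bis(methoxymethoxy)benzene
Product: 32 (1S,2S,3S,7S)-2-bromo-1-ArA-7-ArM-3-ArB-5-methylcyclohept-4-en-1-ol, via aryllithium 30 (not isolated), via arylcerium dichloride 31 (not isolated)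
Conditions: 8, n-BuLi, THF, −78 °C; CeCl3, −78 °C; then 29, −78 °C; AcOH
Reagents that add atoms: none
Why: Organocerium 1,2-addition, chosen for low basicity toward the C7 proton and the C–Br bond; the bulky aryl group enters on the face away from bromine and the C7 aryl, setting C1 with oxygen cis to bromine.

Step 22
Reactants: 32 (1S,2S,3S,7S)-2-bromo-1-ArA-7-ArM-3-ArB-5-methylcyclohept-4-en-1-ol
Product: 34 ArA (3R,4R,5R)-3-ArB-5-ArM-1-methylcyclohex-1-en-4-yl ketone (ring B), via potassium alkoxide 33 (not isolated)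
Conditions: KN(SiMe3)2 (1.0 equiv), THF, −78 → 0 °C
Reagents that add atoms: none
Why: Deprotonation gives alkoxide 33, whose oxyanion pushes while the C1–C7 ring bond, antiperiplanar to the equatorial C2–Br bond, shifts to C2 and bromide leaves, so the carbinol carbon becomes the exocyclic C=O. This is the semipinacol rearrangement of a halohydrin alkoxide, the ring contraction known for aryl-metal adducts of α-halocycloalkanones and related to the quasi-Favorskii shift. Ring B is closed by this intramolecular, invertive displacement of bromide by the migrating carbon, a concerted 1,2-shift that contracts the seven-membered ring without a free cation. The new stereocentre, ring B C4, is set by inversion at the bromine-bearing carbon and so is controlled by C2; the migrating C7 keeps its configuration and becomes C5. Bromine cis to the C7 aryl and trans to ArB is thereby turned into an acyl group cis to the C5 aryl and trans to ArB. The step needs ring-bond migration in preference to aryl migration and to epoxide formation. Oxygen is cis to bromine and cannot attack from the rear; in the chair with ArB, Br and the C7 aryl equatorial, the aryl on C1 is gauche to C–Br and only the C1–C7 bond is anti. One equivalent of a soluble base is used so that none is left to enolise the product at C4.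

Step 23
Reactants: 34 ArA (3R,4R,5R)-3-ArB-5-ArM-1-methylcyclohex-1-en-4-yl ketone
Product: 35 the ketone 34 with Me3Sn in place of Br on ArB
Conditions: Me3SnSnMe3, Pd(PPh3)4 (5 mol%), toluene, 100 °C
Reagents that add atoms: hexamethylditin, C[Sn](C)(C)[Sn](C)(C)C
Why: Palladium-catalysed stannylation of the aryl bromide under neutral conditions; the aryl chloride does not react with this catalyst.

Step 24
Reactants: 35 the ketone 34 with Me3Sn in place of Br on ArB, 5 (2E)-3-ArM-prop-2-enoic acid
Product: 37 the ketone 34 with (2E)-3-ArM-prop-2-enoyl in place of Br on ArB, via acid chloride 36 (not isolated)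
Conditions: 5, 1-chloro-N,N,2-trimethylprop-1-en-1-amine, CH2Cl2, 0 °C; then 35, Pd2(dba)3, P(2-furyl)3, toluene, 60 °C
Reagents that add atoms: none
Why: The acid chloride, made without HCl by the chloroenamine, undergoes Stille acylation to give the E aryl enone with no base present.

Step 25
Reactants: 37 the ketone 34 with (2E)-3-ArM-prop-2-enoyl in place of Br on ArB, 10 4,4,5,5-tetramethyl-2-[(1E)-3-methylbuta-1,3-dien-1-yl]-1,3,2-dioxaborolane
Product: 39 the enone 37 with (1E)-3-methylbuta-1,3-dienyl in place of Cl on ArA and OH in place of the silyl ether, via silyl ether 38 (not isolated)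
Conditions: Pd(OAc)2, XPhos, K3PO4, THF/H2O, 60 °C; then Bu4NF, AcOH, THF, 0 °C
Reagents that add atoms: none
Why: Suzuki–Miyaura coupling of the electron-rich aryl chloride with a dialkylbiarylphosphine ligand installs the E diene; buffered fluoride then frees the phenol ortho to the enone carbonyl.

Step 26
Reactants: 39 the enone–diene with the free ortho phenol
Product: 40 heptakis(methoxymethyl) ether of 41 with the ArB phenol ortho to the ring A carbonyl free
Conditions: VANOL (whichever enantiomer delivers 40), BH3·THF, AcOH, THF, 25 °C; then 39 (2 mM), 25 → 40 °C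
Reagents that add atoms: none
Why: The ortho-hydroxy enone is held as a chiral borate chelate that lowers its LUMO and shields one face; intramolecular Diels–Alder reaction with the E diene through the endo transition state closes ring A and the 12-membered ring, giving C3/C4 cis (endo), C4/C5 trans (E enone) and the absolute sense from the ligand.

Step 27
Reactants: 40 heptakis(methoxymethyl) ether of 41
Product: 41 CNP0244682.3
Conditions: HCl (3 M aq), MeOH/THF, 40 °C
Reagents that add atoms: none
Why: Acid-catalysed acetal exchange removes all seven methoxymethyl groups under conditions mild enough for the alkenes and the C4 centres.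

## Compound list

1 | 2,4-dihydroxybenzaldehyde | O=Cc1ccc(O)cc1O | starting material
2 | 2,4-bis(methoxymethoxy)benzaldehyde | O=Cc1ccc(OCOC)cc1OCOC | intermediate
3 | [2,4-bis(methoxymethoxy)phenyl]methanol | OCc1ccc(OCOC)cc1OCOC | intermediate
4 | 1-(chloromethyl)-2,4-bis(methoxymethoxy)benzene | ClCc1ccc(OCOC)cc1OCOC | intermediate
5 | (2E)-3-[2,4-bis(methoxymethoxy)phenyl]prop-2-enoic acid | OC(=O)/C=C/c1ccc(OCOC)cc1OCOC | intermediate
6 | 4-chlorobenzene-1,3-diol | Oc1ccc(Cl)c(O)c1 | starting material
7 | 4-bromo-6-chlorobenzene-1,3-diol | Oc1cc(O)c(Br)cc1Cl | intermediate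
8 | 1-bromo-5-chloro-2,4-bis(methoxymethoxy)benzene | COCOc1cc(OCOC)c(Br)cc1Cl | intermediate
9 | 2-methylbut-1-en-3-yne | CC(=C)C#C | starting material
10 | 4,4,5,5-tetramethyl-2-[(1E)-3-methylbuta-1,3-dien-1-yl]-1,3,2-dioxaborolane | CC(=C)/C=C/B1OC(C)(C)C(C)(C)O1 | intermediate
11 | 5-bromo-2,4-dihydroxybenzaldehyde | O=Cc1cc(Br)c(O)cc1O | starting material
12 | 5-bromo-2-hydroxy-4-(triisopropylsilyloxy)benzaldehyde | O=Cc1cc(Br)c(O[Si](C(C)C)(C(C)C)C(C)C)cc1O | intermediate
13 | 5-bromo-2-(methoxymethoxy)-4-(triisopropylsilyloxy)benzaldehyde | O=Cc1cc(Br)c(O[Si](C(C)C)(C(C)C)C(C)C)cc1OCOC | intermediate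
14 | (2E)-3-[5-bromo-2-(methoxymethoxy)-4-(triisopropylsilyloxy)phenyl]prop-2-enoic acid | OC(=O)/C=C/c1cc(Br)c(O[Si](C(C)C)(C(C)C)C(C)C)cc1OCOC | intermediate
15 | mixed anhydride of 14 with pivalic acid | CC(C)(C)C(=O)OC(=O)/C=C/c1cc(Br)c(O[Si](C(C)C)(C(C)C)C(C)C)cc1OCOC | intermediate
16 | (4R)-4-benzyl-3-[(2E)-3-ArB-prop-2-enoyl]-1,3-oxazolidin-2-one | O=C(/C=C/c1cc(Br)c(O[Si](C(C)C)(C(C)C)C(C)C)cc1OCOC)N1[C@H](Cc2ccccc2)COC1=O | intermediate
17 | (4R)-4-benzyl-3-[(3S)-3-ArB-pent-4-enoyl]-1,3-oxazolidin-2-one | C=C[C@@H](c1cc(Br)c(O[Si](C(C)C)(C(C)C)C(C)C)cc1OCOC)CC(=O)N1[C@H](Cc2ccccc2)COC1=O | intermediate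
18 | (4R)-4-benzyl-3-[(2R,3S)-2-hydroxy-3-ArB-pent-4-enoyl]-1,3-oxazolidin-2-one | C=C[C@@H](c1cc(Br)c(O[Si](C(C)C)(C(C)C)C(C)C)cc1OCOC)[C@@H](O)C(=O)N1[C@H](Cc2ccccc2)COC1=O | intermediate
19 | (2R,3S)-2-hydroxy-N-methoxy-N-methyl-3-ArB-pent-4-enamide | C=C[C@@H](c1cc(Br)c(O[Si](C(C)C)(C(C)C)C(C)C)cc1OCOC)[C@@H](O)C(=O)N(C)OC | intermediate
20 | (2R,3S)-N-methoxy-N-methyl-3-ArB-2-(triethylsilyloxy)pent-4-enamide | C=C[C@@H](c1cc(Br)c(O[Si](C(C)C)(C(C)C)C(C)C)cc1OCOC)[C@@H](O[Si](CC)(CC)CC)C(=O)N(C)OC | intermediate
21 | [2,4-bis(methoxymethoxy)benzyl]magnesium chloride | Cl[Mg]Cc1ccc(OCOC)cc1OCOC | intermediate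
22 | (3R,4S)-1-ArM-4-ArB-3-(triethylsilyloxy)hex-5-en-2-one | C=C[C@@H](c1cc(Br)c(O[Si](C(C)C)(C(C)C)C(C)C)cc1OCOC)[C@@H](O[Si](CC)(CC)CC)C(=O)Cc1ccc(OCOC)cc1OCOC | intermediate
23 | 3-chloro-2-methylprop-1-ene | CC(=C)CCl | starting material
24 | (6R,7S)-4-ArM-7-ArB-2-methyl-6-(triethylsilyloxy)nona-1,8-dien-5-one, both C4 epimers | C=C[C@@H](c1cc(Br)c(O[Si](C(C)C)(C(C)C)C(C)C)cc1OCOC)[C@@H](O[Si](CC)(CC)CC)C(=O)C(CC(C)=C)c1ccc(OCOC)cc1OCOC | intermediate
25 | (2R,3S)-7-ArM-3-ArB-5-methyl-2-(triethylsilyloxy)cyclohept-4-en-1-one, C7-epimer mixture | CC1=C[C@@H](c2cc(Br)c(O[Si](C(C)C)(C(C)C)C(C)C)cc2OCOC)[C@@H](O[Si](CC)(CC)CC)C(=O)C(c2ccc(OCOC)cc2OCOC)C1 | intermediate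
26 | (2R,3S,7S)-7-ArM-3-ArB-5-methyl-2-(triethylsilyloxy)cyclohept-4-en-1-one | CC1=C[C@@H](c2cc(Br)c(O[Si](C(C)C)(C(C)C)C(C)C)cc2OCOC)[C@@H](O[Si](CC)(CC)CC)C(=O)[C@H](c2ccc(OCOC)cc2OCOC)C1 | intermediate
27 | (2R,3S,7S)-2-hydroxy-7-ArM-3-ArB-5-methylcyclohept-4-en-1-one | CC1=C[C@@H](c2cc(Br)c(O[Si](C(C)C)(C(C)C)C(C)C)cc2OCOC)[C@@H](O)C(=O)[C@H](c2ccc(OCOC)cc2OCOC)C1 | intermediate
28 | (2R,3S,7S)-7-ArM-3-ArB-5-methyl-1-oxocyclohept-4-en-2-yl trifluoromethanesulfonate | CC1=C[C@@H](c2cc(Br)c(O[Si](C(C)C)(C(C)C)C(C)C)cc2OCOC)[C@@H](OS(=O)(=O)C(F)(F)F)C(=O)[C@H](c2ccc(OCOC)cc2OCOC)C1 | intermediate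
29 | (2S,3S,7S)-2-bromo-7-ArM-3-ArB-5-methylcyclohept-4-en-1-one | CC1=C[C@@H](c2cc(Br)c(O[Si](C(C)C)(C(C)C)C(C)C)cc2OCOC)[C@H](Br)C(=O)[C@H](c2ccc(OCOC)cc2OCOC)C1 | intermediate
30 | [5-chloro-2,4-bis(methoxymethoxy)phenyl]lithium | [Li]c1cc(Cl)c(OCOC)cc1OCOC | intermediate
31 | dichloro[5-chloro-2,4-bis(methoxymethoxy)phenyl]cerium | Cl[Ce](Cl)c1cc(Cl)c(OCOC)cc1OCOC | intermediate
32 | (1S,2S,3S,7S)-2-bromo-1-ArA-7-ArM-3-ArB-5-methylcyclohept-4-en-1-ol (cis-bromohydrin) | CC1=C[C@@H](c2cc(Br)c(O[Si](C(C)C)(C(C)C)C(C)C)cc2OCOC)[C@H](Br)[C@@](O)(c2cc(Cl)c(OCOC)cc2OCOC)[C@H](c2ccc(OCOC)cc2OCOC)C1 | intermediate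
33 | potassium alkoxide of 32 | CC1=C[C@@H](c2cc(Br)c(O[Si](C(C)C)(C(C)C)C(C)C)cc2OCOC)[C@H](Br)[C@@]([O-])(c2cc(Cl)c(OCOC)cc2OCOC)[C@H](c2ccc(OCOC)cc2OCOC)C1.[K+] | intermediate
34 | ArA (3R,4R,5R)-3-ArB-5-ArM-1-methylcyclohex-1-en-4-yl ketone (ring B ketone) | CC1=C[C@@H](c2cc(Br)c(O[Si](C(C)C)(C(C)C)C(C)C)cc2OCOC)[C@H](C(=O)c2cc(Cl)c(OCOC)cc2OCOC)[C@H](c2ccc(OCOC)cc2OCOC)C1 | intermediate
35 | ketone 34 with trimethylstannyl in place of Br on ArB | CC1=C[C@@H](c2cc([Sn](C)(C)C)c(O[Si](C(C)C)(C(C)C)C(C)C)cc2OCOC)[C@H](C(=O)c2cc(Cl)c(OCOC)cc2OCOC)[C@H](c2ccc(OCOC)cc2OCOC)C1 | intermediate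
36 | (2E)-3-[2,4-bis(methoxymethoxy)phenyl]prop-2-enoyl chloride | O=C(Cl)/C=C/c1ccc(OCOC)cc1OCOC | intermediate
37 | ketone 34 with (2E)-3-ArM-prop-2-enoyl in place of Br on ArB | CC1=C[C@@H](c2cc(C(=O)/C=C/c3ccc(OCOC)cc3OCOC)c(O[Si](C(C)C)(C(C)C)C(C)C)cc2OCOC)[C@H](C(=O)c2cc(Cl)c(OCOC)cc2OCOC)[C@H](c2ccc(OCOC)cc2OCOC)C1 | intermediate
38 | enone 37 with (1E)-3-methylbuta-1,3-dienyl in place of Cl on ArA | CC1=C[C@@H](c2cc(C(=O)/C=C/c3ccc(OCOC)cc3OCOC)c(O[Si](C(C)C)(C(C)C)C(C)C)cc2OCOC)[C@H](C(=O)c2cc(/C=C/C(C)=C)c(OCOC)cc2OCOC)[C@H](c2ccc(OCOC)cc2OCOC)C1 | intermediate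
39 | enone–diene 38 with OH in place of the triisopropylsilyl ether | CC1=C[C@@H](c2cc(C(=O)/C=C/c3ccc(OCOC)cc3OCOC)c(O)cc2OCOC)[C@H](C(=O)c2cc(/C=C/C(C)=C)c(OCOC)cc2OCOC)[C@H](c2ccc(OCOC)cc2OCOC)C1 | intermediate
40 | heptakis(methoxymethyl) ether of 41, ArB phenol ortho to the ring A carbonyl free; ring A (3R,4S,5R), ring B (3R,4R,5R) | CC1=C[C@H]2c3cc(c(OCOC)cc3OCOC)C(=O)[C@H]3[C@@H](C=C(C)C[C@H]3c3ccc(OCOC)cc3OCOC)c3cc(c(O)cc3OCOC)C(=O)[C@H]2[C@H](c2ccc(OCOC)cc2OCOC)C1 | intermediate
41 | CNP0244682.3; ring A (3R,4S,5R), ring B (3R,4R,5R) | CC1=C[C@H]2c3cc(c(O)cc3O)C(=O)[C@H]3[C@@H](C=C(C)C[C@H]3c3ccc(O)cc3O)c3cc(c(O)cc3O)C(=O)[C@H]2[C@H](c2ccc(O)cc2O)C1 | target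

## Step count and risks

Total: 27 steps. Longest linear sequence: 20 steps (steps 8–27, from 11).

**Step 22 (key step).** The most likely failure is aryl migration in place of ring-bond migration, which happens if the molecule reacts through a conformer with axial bromine. A second risk is loss of HBr toward C3, and a third is enolisation of the product at C4 by excess base.
Fallback: from 29, returning at 34. The aryl group is delivered as [5-chloro-2,4-bis(methoxymethoxy)phenyl]magnesium bromide F1 (from 8 and i-PrMgCl·LiCl). The bromomagnesium alkoxide F2 is not quenched but warmed in toluene, so that magnesium assists the departure of bromide while the alkoxide is only weakly basic. Addition and contraction are thus folded into one operation under electrophilic assistance.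

**Step 26.** The chiral template may be mismatched with the preference of the tether, giving the wrong face or the exo adduct, and dimerisation may compete with the 12-membered closure.
Fallback: from 38, isolated before desilylation, returning at 40. Thermal intramolecular cycloaddition in toluene at 110–140 °C under high dilution, with no Lewis acid and with facial control left to the ring B tether, gives the silyl-protected macrocycle F3. Bu4NF/AcOH then gives 40.

**Step 21.** Halogen–metal exchange at the secondary C–Br bond, or deprotonation at the benzylic C7 followed by Favorskii-type closure, may compete with carbonyl addition.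
Fallback: from 27, returning at 34. Triflation and displacement with Bu4NCl give the α-chloro ketone F4, whose C–Cl bond resists exchange and ionises less readily. Arylcerium 31 adds to give chlorohydrin F5, and KN(SiMe3)2 with warming to 40 °C contracts it to 34.

**Step 24.** Transmetalation from the stannane ortho to the bulky silyl ether may be slow, allowing decarbonylation of the acylpalladium or protodestannylation.
Fallback: from 34, returning at 37. Stille coupling with tributyl(1-ethoxyvinyl)stannane and brief dilute acid give the methyl ketone F6. Its boron enolate (Bu2BOTf, iPr2NEt, −78 °C), formed only at the methyl group, adds to aldehyde 2 to give the β-hydroxy ketone F7. MsCl/Et3N then DBU eliminates to the E enone 37.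

## Further compounds

F1 | step 22 | [5-chloro-2,4-bis(methoxymethoxy)phenyl]magnesium bromide | Br[Mg]c1cc(Cl)c(OCOC)cc1OCOC
F2 | step 22 | bromomagnesium alkoxide of 32 | CC1=C[C@@H](c2cc(Br)c(O[Si](C(C)C)(C(C)C)C(C)C)cc2OCOC)[C@H](Br)[C@@](O[Mg]Br)(c2cc(Cl)c(OCOC)cc2OCOC)[C@H](c2ccc(OCOC)cc2OCOC)C1
F3 | step 26 | triisopropylsilyl ether of 40 | CC1=C[C@H]2c3cc(c(OCOC)cc3OCOC)C(=O)[C@H]3[C@@H](C=C(C)C[C@H]3c3ccc(OCOC)cc3OCOC)c3cc(c(O[Si](C(C)C)(C(C)C)C(C)C)cc3OCOC)C(=O)[C@H]2[C@H](c2ccc(OCOC)cc2OCOC)C1
F4 | step 21 | (2S,3S,7S)-2-chloro-7-ArM-3-ArB-5-methylcyclohept-4-en-1-one | CC1=C[C@@H](c2cc(Br)c(O[Si](C(C)C)(C(C)C)C(C)C)cc2OCOC)[C@H](Cl)C(=O)[C@H](c2ccc(OCOC)cc2OCOC)C1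
F5 | step 21 | (1S,2S,3S,7S)-2-chloro-1-ArA-7-ArM-3-ArB-5-methylcyclohept-4-en-1-ol | CC1=C[C@@H](c2cc(Br)c(O[Si](C(C)C)(C(C)C)C(C)C)cc2OCOC)[C@H](Cl)[C@@](O)(c2cc(Cl)c(OCOC)cc2OCOC)[C@H](c2ccc(OCOC)cc2OCOC)C1
F6 | step 24 | ketone 34 with acetyl in place of Br on ArB | CC1=C[C@@H](c2cc(C(C)=O)c(O[Si](C(C)C)(C(C)C)C(C)C)cc2OCOC)[C@H](C(=O)c2cc(Cl)c(OCOC)cc2OCOC)[C@H](c2ccc(OCOC)cc2OCOC)C1
F7 | step 24 | ketone 34 with 3-hydroxy-3-ArM-propanoyl in place of Br on ArB | CC1=C[C@@H](c2cc(C(=O)CC(O)c3ccc(OCOC)cc3OCOC)c(O[Si](C(C)C)(C(C)C)C(C)C)cc2OCOC)[C@H](C(=O)c2cc(Cl)c(OCOC)cc2OCOC)[C@H](c2ccc(OCOC)cc2OCOC)C1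
A1 | alternative 1 | heptakis(methoxymethyl) ether of the target with the ortho phenol of the ring B C5 aryl free | CC1=C[C@H]2c3cc(c(OCOC)cc3OCOC)C(=O)[C@H]3[C@@H](C=C(C)C[C@H]3c3ccc(OCOC)cc3O)c3cc(c(OCOC)cc3OCOC)C(=O)[C@H]2[C@H](c2ccc(OCOC)cc2OCOC)C1
A2 | alternative 2 | cis-fused ring A lactone with the C3–ArA bond in place | CC1=C[C@H]2c3cc(Br)c(OCOC)cc3OC(=O)[C@H]2[C@H](c2ccc(OCOC)cc2OCOC)C1
A3 | alternative 3 | hexakis(methoxymethyl) ether of the target with both ketone-flanking phenols free | CC1=C[C@H]2c3cc(c(O)cc3OCOC)C(=O)[C@H]3[C@@H](C=C(C)C[C@H]3c3ccc(OCOC)cc3OCOC)c3cc(c(O)cc3OCOC)C(=O)[C@H]2[C@H](c2ccc(OCOC)cc2OCOC)C1
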